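**Retrosynthetic overview**

- The target comes from one hydrogenolysis of a penta-O-benzyl aryl bromide, which cleaves five O–CH2Ph bonds and the C2–Br bond of ring A.
- The strategy rests on ring A, a hexasubstituted benzene (C1 OMe, C2 H, C3 OH, C4 4-hydroxybenzyl, C5 CH2CH2–ring B, C6 4-hydroxybenzyl). C2–C3–C4–C5 is taken as C3–C6 of a 2-pyrone and C6–C1 as the C=C of a ketene dimethyl acetal. A [4+2] addition with loss of CO2 and MeOH forms C5–C6 and C1–C2 and leaves the C1 methyl ether.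
- The pyrone comes from lactonization of a 3,5-diketo ester made by two γ-selective dianion reactions on methyl acetoacetate (benzylation, then acylation with the ring-B propanoyl imidazole), followed by C3 bromination and 4-O-benzylation.
- The ring-B acid comes from Negishi benzylation of 5-benzyloxy-2-bromobenzaldehyde and a Meldrum's acid/formate reductive homologation. The ketene acetal comes from the Pinner orthoester of 3-(4-benzyloxyphenyl)propanenitrile by loss of methanol.
- Ring order: the four outer benzene rings are bought; the pyranone ring is made first and is then traded for ring A, the only carbocycle that is constructed.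

Key step: step 12

Remark: a bromine is carried at pyrone C3 (ring A C2) as a removable acceptor, because a 4-alkoxy-2-pyrone is an electron-rich diene; it leaves in the last step together with the benzyl groups.
Remark: the ketene acetal is derived from a nitrile, because its orthoester precursor is reached by a Pinner reaction and not from a methyl ester; the target has no stereocentre.

**Route**

Step 1
Reactants: 1 2-bromo-5-hydroxybenzaldehyde
Product: 2 5-(benzyloxy)-2-bromobenzaldehyde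
Conditions: BnBr, K2CO3, DMF, 25 °C
Reagents that add atoms: benzyl bromide, BrCc1ccccc1
Why: Williamson ether synthesis on the only acidic O–H; the aldehyde and the aryl bromide should be inert to carbonate and benzyl bromide.

Step 2
Reactants: 2 5-(benzyloxy)-2-bromobenzaldehyde; 3 4-(benzyloxy)benzyl chloride
Product: 5 5-(benzyloxy)-2-[4-(benzyloxy)benzyl]benzaldehyde, via [4-(benzyloxy)benzyl]zinc chloride 4 (not isolated)
Conditions: 3, Zn dust, LiCl, THF, 25 °C; then 2, Pd(OAc)2 (2 mol %), SPhos (4 mol %), THF, 25 °C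
Reagents that add atoms: none
Why: LiCl-promoted zinc insertion into the benzylic chloride followed by Negishi cross-coupling at the aryl C–Br bond, which should outrun the slow uncatalysed addition of a benzylzinc halide to the aldehyde.

Step 3
Reactants: 5 5-(benzyloxy)-2-[4-(benzyloxy)benzyl]benzaldehyde; 6 Meldrum's acid
Product: 9 3-{5-(benzyloxy)-2-[4-(benzyloxy)benzyl]phenyl}propanoic acid, via arylidene Meldrum's acid 7 (not isolated), via benzyl Meldrum's acid 8 (not isolated)
Conditions: HCO2H/Et3N (5:2), 95 °C; then aq. HCl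
Reagents that add atoms: water, O
Why: Domino Knoevenagel condensation, formate transfer reduction of the alkylidene Meldrum's acid and hydrolysis–decarboxylation should give the 3-arylpropanoic acid in one flask, and without a hydrogenation metal the benzyl ethers stay on.

Step 4
Reactants: 10 methyl acetoacetate; 3 4-(benzyloxy)benzyl chloride
Product: 12 methyl 5-[4-(benzyloxy)phenyl]-3-oxopentanoate, via sodium lithium dianion of methyl acetoacetate 11 (not isolated)
Conditions: NaH, THF, 0 °C; n-BuLi, 0 °C; then 3, 0 → 25 °C; aq. HCl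
Reagents that add atoms: none
Why: Huckin–Weiler alkylation, in which the more basic terminal carbanion of the acetoacetate dianion is the one that attacks the benzylic chloride.

Step 5
Reactants: 9 3-{5-(benzyloxy)-2-[4-(benzyloxy)benzyl]phenyl}propanoic acid; 12 methyl 5-[4-(benzyloxy)phenyl]-3-oxopentanoate
Product: 15 methyl 4-[4-(benzyloxy)benzyl]-7-{5-(benzyloxy)-2-[4-(benzyloxy)benzyl]phenyl}-3,5-dioxoheptanoate, via acyl imidazole 13 (not isolated), via dilithium dianion of keto ester 14 (not isolated)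
Conditions: 9, 1,1'-carbonyldiimidazole, THF, 25 °C; 12 (3 equiv), LiN(i-Pr)2 (6 equiv), THF, −78 → 0 °C; 13 added at −78 °C; aq. HCl
Reagents that add atoms: none
Why: Claisen-type γ-acylation of a β-keto ester dianion by an N-acylimidazole, run with excess dianion because imidazole and the more acidic tricarbonyl product each consume one equivalent; the new C4 centre is racemic and enolizable and disappears in step 6.

Step 6
Reactants: 15 methyl 4-[4-(benzyloxy)benzyl]-7-{5-(benzyloxy)-2-[4-(benzyloxy)benzyl]phenyl}-3,5-dioxoheptanoate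
Product: 16 5-[4-(benzyloxy)benzyl]-6-(2-{5-(benzyloxy)-2-[4-(benzyloxy)benzyl]phenyl}ethyl)-4-hydroxy-2H-pyran-2-one
Conditions: DBU, PhMe, 80 °C; aq. HCl
Reagents that add atoms: none
Why: Base-mediated lactonization of a 3,5-diketo ester, in which the C5 enol oxygen attacks the ester and methanol is lost to give the 4-hydroxy-2-pyrone.

Step 7
Reactants: 16 5-[4-(benzyloxy)benzyl]-6-(2-{5-(benzyloxy)-2-[4-(benzyloxy)benzyl]phenyl}ethyl)-4-hydroxy-2H-pyran-2-one
Product: 17 3-bromo-5-[4-(benzyloxy)benzyl]-6-(2-{5-(benzyloxy)-2-[4-(benzyloxy)benzyl]phenyl}ethyl)-4-hydroxy-2H-pyran-2-one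
Conditions: NBS (1.0 equiv), CH2Cl2, 0 °C
Reagents that add atoms: N-bromosuccinimide, O=C1CCC(=O)N1Br
Why: Electrophilic bromination at the enolic C3 of the 4-hydroxy-2-pyrone, a vinylogous β-dicarbonyl carbon that should react far faster than the alkoxyarene rings.

Step 8
Reactants: 17 3-bromo-5-[4-(benzyloxy)benzyl]-6-(2-{5-(benzyloxy)-2-[4-(benzyloxy)benzyl]phenyl}ethyl)-4-hydroxy-2H-pyran-2-one
Product: 18 4-(benzyloxy)-3-bromo-5-[4-(benzyloxy)benzyl]-6-(2-{5-(benzyloxy)-2-[4-(benzyloxy)benzyl]phenyl}ethyl)-2H-pyran-2-one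
Conditions: BnBr, K2CO3, DMF, 40 °C
Reagents that add atoms: benzyl bromide, BrCc1ccccc1
Why: O-alkylation of the vinylogous acid with a soft benzylic halide and carbonate should favour the 4-alkoxy-2-pyrone over the 2-alkoxy-4-pyranone, and C-alkylation is blocked by the C3 bromine.

Step 9
Reactants: 19 3-(4-hydroxyphenyl)propanenitrile
Product: 20 3-[4-(benzyloxy)phenyl]propanenitrile
Conditions: BnBr, K2CO3, acetone, reflux
Reagents that add atoms: benzyl bromide, BrCc1ccccc1
Why: Williamson ether synthesis on the phenol; the nitrile is untouched.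

Step 10
Reactants: 20 3-[4-(benzyloxy)phenyl]propanenitrile
Product: 22 1-(benzyloxy)-4-(3,3,3-trimethoxypropyl)benzene, via imidate hydrochloride 21 (not isolated)
Conditions: HCl (g), MeOH (1.1 equiv), Et2O, 0 °C; then MeOH, hexane, 25 °C
Reagents that add atoms: methanol, CO
Why: Pinner reaction, in which the nitrile is converted under anhydrous HCl into the methyl imidate hydrochloride and methanolysis of that salt gives the trimethyl orthoester and ammonium chloride.

Step 11
Reactants: 22 1-(benzyloxy)-4-(3,3,3-trimethoxypropyl)benzene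
Product: 23 1-(benzyloxy)-4-(3,3-dimethoxyprop-2-en-1-yl)benzene
Conditions: Me3SiOTf, i-Pr2NEt, CH2Cl2, −20 → 25 °C; filtration through basic alumina
Reagents that add atoms: none
Why: Gassman-type elimination, in which the silyl triflate ionizes the orthoester to a dialkoxycarbenium ion and the hindered amine removes the α-proton to give the ketene dimethyl acetal.

Step 12
Reactants: 18 4-(benzyloxy)-3-bromo-5-[4-(benzyloxy)benzyl]-6-(2-{5-(benzyloxy)-2-[4-(benzyloxy)benzyl]phenyl}ethyl)-2H-pyran-2-one; 23 1-(benzyloxy)-4-(3,3-dimethoxyprop-2-en-1-yl)benzene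
Product: 26 1-(benzyloxy)-2-bromo-3-methoxy-4,6-bis[4-(benzyloxy)benzyl]-5-(2-{5-(benzyloxy)-2-[4-(benzyloxy)benzyl]phenyl}ethyl)benzene, via bridged bicyclic lactone 24 (not isolated), via dimethoxy cyclohexadiene 25 (not isolated)
Conditions: 23 (4 equiv), CH2Cl2, 12 kbar, 40 °C; then mesitylene, 150 °C
Reagents that add atoms: none
Why: Proposed new method: the nucleophilic β-carbon of ketene acetal 23 should add to C6 of pyrone 18 (the δ-terminus of the dienyl lactone) while C3 closes onto the dialkoxycarbenium carbon, an asynchronous inverse-demand [4+2] cycloaddition that closes ring A as a six-membered carbocycle and gives bridged lactone 24; retro-[4+2] loss of CO2 then gives diene 25, and 1,2-elimination of methanol from the acetal carbon and the adjacent C–H aromatizes it to 26. The closest known reaction type is the cycloaddition of 3-carbomethoxy-2-pyrones with 1,1-dimethoxyethylene to give salicylate methyl ethers, together with the cycloadditions of 3-bromo-2-pyrones with enol ethers; what has not been shown is a 4-alkoxy-5,6-dialkyl-2-pyrone reacting with a β-substituted ketene acetal. Because the 4-benzyloxy group raises the LUMO of the diene, the C3 bromine serves as an inductive acceptor and high pressure is used to exploit the negative activation volume and to overcome the congestion at C6. The three stereocentres of 24 are transient and vanish on aromatization, so no stereocontrol is needed. The only selectivity required is regiochemical (acetal carbon to C3, benzyl-bearing carbon to C6), and it should follow from the polarization of both partners: the ketene acetal is nucleophilic only at its β-carbon and the pyrone is electrophilic at C6, so the methoxy group ends up next to the bromine-bearing carbon and the new benzyl group next to the bridge carbon.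

Step 13
Reactants: 26 1-(benzyloxy)-2-bromo-3-methoxy-4,6-bis[4-(benzyloxy)benzyl]-5-(2-{5-(benzyloxy)-2-[4-(benzyloxy)benzyl]phenyl}ethyl)benzene
Product: 27 2,4-bis(4-hydroxybenzyl)-3-{2-[5-hydroxy-2-(4-hydroxybenzyl)phenyl]ethyl}-5-methoxyphenol (CNP0147493.0)
Conditions: H2 (1 atm), 10% Pd/C, NaOAc, THF/MeOH, 25 °C
Reagents that add atoms: none
Why: Catalytic hydrogenolysis should cleave the five aryl benzyl ethers and the aryl C–Br bond in the same operation, with acetate taking up the HBr so that the catalyst stays active and no amine is present to slow the debenzylation.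

**Compound list**

1 | 2-bromo-5-hydroxybenzaldehyde | O=Cc1cc(O)ccc1Br | starting material
2 | 5-(benzyloxy)-2-bromobenzaldehyde | O=Cc1cc(OCc2ccccc2)ccc1Br | intermediate
3 | 4-(benzyloxy)benzyl chloride | ClCc1ccc(OCc2ccccc2)cc1 | starting material
4 | [4-(benzyloxy)benzyl]zinc chloride | Cl[Zn]Cc1ccc(OCc2ccccc2)cc1 | intermediate (not isolated)
5 | 5-(benzyloxy)-2-[4-(benzyloxy)benzyl]benzaldehyde | O=Cc1cc(OCc2ccccc2)ccc1Cc1ccc(OCc2ccccc2)cc1 | intermediate
6 | Meldrum's acid (2,2-dimethyl-1,3-dioxane-4,6-dione) | CC1(C)OC(=O)CC(=O)O1 | starting material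
7 | 5-{5-(benzyloxy)-2-[4-(benzyloxy)benzyl]benzylidene}-2,2-dimethyl-1,3-dioxane-4,6-dione | CC1(C)OC(=O)C(=Cc2cc(OCc3ccccc3)ccc2Cc2ccc(OCc3ccccc3)cc2)C(=O)O1 | intermediate (not isolated)
8 | 5-{5-(benzyloxy)-2-[4-(benzyloxy)benzyl]benzyl}-2,2-dimethyl-1,3-dioxane-4,6-dione | CC1(C)OC(=O)C(Cc2cc(OCc3ccccc3)ccc2Cc2ccc(OCc3ccccc3)cc2)C(=O)O1 | intermediate (not isolated)
9 | 3-{5-(benzyloxy)-2-[4-(benzyloxy)benzyl]phenyl}propanoic acid | OC(=O)CCc1cc(OCc2ccccc2)ccc1Cc1ccc(OCc2ccccc2)cc1 | intermediate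
10 | methyl acetoacetate | COC(=O)CC(C)=O | starting material
11 | sodium lithium C2,C4-dianion of methyl acetoacetate | COC(=O)[CH-]C(=O)[CH2-].[Na+].[Li+] | intermediate (not isolated)
12 | methyl 5-[4-(benzyloxy)phenyl]-3-oxopentanoate | COC(=O)CC(=O)CCc1ccc(OCc2ccccc2)cc1 | intermediate
13 | 1-(3-{5-(benzyloxy)-2-[4-(benzyloxy)benzyl]phenyl}propanoyl)imidazole | O=C(CCc1cc(OCc2ccccc2)ccc1Cc1ccc(OCc2ccccc2)cc1)n1ccnc1 | intermediate (not isolated)
14 | dilithium C2,C4-dianion of methyl 5-[4-(benzyloxy)phenyl]-3-oxopentanoate | COC(=O)[CH-]C(=O)[CH-]Cc1ccc(OCc2ccccc2)cc1.[Li+].[Li+] | intermediate (not isolated)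
15 | methyl 4-[4-(benzyloxy)benzyl]-7-{5-(benzyloxy)-2-[4-(benzyloxy)benzyl]phenyl}-3,5-dioxoheptanoate (racemic at C4, enolizable) | COC(=O)CC(=O)C(Cc1ccc(OCc2ccccc2)cc1)C(=O)CCc1cc(OCc2ccccc2)ccc1Cc1ccc(OCc2ccccc2)cc1 | intermediate
16 | 5-[4-(benzyloxy)benzyl]-6-(2-{5-(benzyloxy)-2-[4-(benzyloxy)benzyl]phenyl}ethyl)-4-hydroxy-2H-pyran-2-one | O=C1C=C(O)C(Cc2ccc(OCc3ccccc3)cc2)=C(CCc2cc(OCc3ccccc3)ccc2Cc2ccc(OCc3ccccc3)cc2)O1 | intermediate
17 | 3-bromo-5-[4-(benzyloxy)benzyl]-6-(2-{5-(benzyloxy)-2-[4-(benzyloxy)benzyl]phenyl}ethyl)-4-hydroxy-2H-pyran-2-one | O=C1OC(CCc2cc(OCc3ccccc3)ccc2Cc2ccc(OCc3ccccc3)cc2)=C(Cc2ccc(OCc3ccccc3)cc2)C(O)=C1Br | intermediate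
18 | 4-(benzyloxy)-3-bromo-5-[4-(benzyloxy)benzyl]-6-(2-{5-(benzyloxy)-2-[4-(benzyloxy)benzyl]phenyl}ethyl)-2H-pyran-2-one | O=C1OC(CCc2cc(OCc3ccccc3)ccc2Cc2ccc(OCc3ccccc3)cc2)=C(Cc2ccc(OCc3ccccc3)cc2)C(OCc2ccccc2)=C1Br | intermediate
19 | 3-(4-hydroxyphenyl)propanenitrile | N#CCCc1ccc(O)cc1 | starting material
20 | 3-[4-(benzyloxy)phenyl]propanenitrile | N#CCCc1ccc(OCc2ccccc2)cc1 | intermediate
21 | methyl 3-[4-(benzyloxy)phenyl]propanimidate hydrochloride | COC(=[NH2+])CCc1ccc(OCc2ccccc2)cc1.[Cl-] | intermediate (not isolated)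
22 | 1-(benzyloxy)-4-(3,3,3-trimethoxypropyl)benzene | COC(OC)(OC)CCc1ccc(OCc2ccccc2)cc1 | intermediate
23 | 1-(benzyloxy)-4-(3,3-dimethoxyprop-2-en-1-yl)benzene | COC(OC)=CCc1ccc(OCc2ccccc2)cc1 | intermediate
24 | 8-(benzyloxy)-4-bromo-5,5-dimethoxy-6,7-bis[4-(benzyloxy)benzyl]-1-(2-{5-(benzyloxy)-2-[4-(benzyloxy)benzyl]phenyl}ethyl)-2-oxabicyclo[2.2.2]oct-7-en-3-one (racemic, mixture of diastereomers) | O=C1OC2(CCc3cc(OCc4ccccc4)ccc3Cc3ccc(OCc4ccccc4)cc3)C(Cc3ccc(OCc4ccccc4)cc3)C(OC)(OC)C1(Br)C(OCc1ccccc1)=C2Cc1ccc(OCc2ccccc2)cc1 | intermediate (not isolated)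
25 | 2-(benzyloxy)-1-bromo-6,6-dimethoxy-3,5-bis[4-(benzyloxy)benzyl]-4-(2-{5-(benzyloxy)-2-[4-(benzyloxy)benzyl]phenyl}ethyl)cyclohexa-1,3-diene (racemic) | COC1(OC)C(Br)=C(OCc2ccccc2)C(Cc2ccc(OCc3ccccc3)cc2)=C(CCc2cc(OCc3ccccc3)ccc2Cc2ccc(OCc3ccccc3)cc2)C1Cc1ccc(OCc2ccccc2)cc1 | intermediate (not isolated)
26 | 1-(benzyloxy)-2-bromo-3-methoxy-4,6-bis[4-(benzyloxy)benzyl]-5-(2-{5-(benzyloxy)-2-[4-(benzyloxy)benzyl]phenyl}ethyl)benzene | COc1c(Br)c(OCc2ccccc2)c(Cc2ccc(OCc3ccccc3)cc2)c(CCc2cc(OCc3ccccc3)ccc2Cc2ccc(OCc3ccccc3)cc2)c1Cc1ccc(OCc2ccccc2)cc1 | intermediate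
27 | 2,4-bis(4-hydroxybenzyl)-3-{2-[5-hydroxy-2-(4-hydroxybenzyl)phenyl]ethyl}-5-methoxyphenol | COc1cc(O)c(Cc2ccc(O)cc2)c(CCc2cc(O)ccc2Cc2ccc(O)cc2)c1Cc1ccc(O)cc1 | target

**Step count**

Total steps: 13. Longest linear sequence: 9 steps (steps 1, 2, 3, 5, 6, 7, 8, 12, 13).

**Steps most likely to fail**

Step 12 (the one step that goes beyond known chemistry). The electron-rich pyrone may fail to engage the ketene acetal, which then hydrolyses or oligomerizes, or addition at C6 may stop at an open-chain conjugate adduct that never closes. The fallback gives up the cycloaddition and builds the bibenzyl by olefination; it sets out from aldehyde 5 and zinc reagent 4 and comes back at target 27. Purchased 3-hydroxy-5-methoxybenzaldehyde would be O-benzylated (BnBr, K2CO3) to 3-(benzyloxy)-5-methoxybenzaldehyde F1. Bromination at both positions ortho to the formyl group (NBS, 2.2 equiv, DMF) should give 3-(benzyloxy)-2,6-dibromo-5-methoxybenzaldehyde F2. A double Negishi coupling with 4 (Pd(OAc)2, SPhos, THF) should give 3-(benzyloxy)-2,6-bis[4-(benzyloxy)benzyl]-5-methoxybenzaldehyde F3. Aldehyde 5 would be reduced (NaBH4, MeOH) to {5-(benzyloxy)-2-[4-(benzyloxy)benzyl]phenyl}methanol F4, converted (PBr3, CH2Cl2) into 4-(benzyloxy)-1-[4-(benzyloxy)benzyl]-2-(bromomethyl)benzene F5, and taken by Arbuzov reaction with P(OEt)3 to diethyl {5-(benzyloxy)-2-[4-(benzyloxy)benzyl]benzyl}phosphonate F6. Horner–Wadsworth–Emmons olefination of F3 with F6 (NaH, THF) should give (E)-1-(benzyloxy)-3-methoxy-4,6-bis[4-(benzyloxy)benzyl]-5-(2-{5-(benzyloxy)-2-[4-(benzyloxy)benzyl]phenyl}ethenyl)benzene F7. Hydrogenation over Pd/C would then saturate the alkene and cleave the five benzyl ethers to give 27.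

Step 5. The hindered γ-substituted dianion may be quenched by proton transfer from imidazole and from the tricarbonyl product faster than it is acylated, or it may be acylated on oxygen. The fallback replaces the acylation by an aldol addition and an oxidation; it sets out from acid 9 and dianion 14 and comes back at diketo ester 15. Acid 9 would be reduced (BH3·THF) to 3-{5-(benzyloxy)-2-[4-(benzyloxy)benzyl]phenyl}propan-1-ol F8 and oxidized (Dess–Martin periodinane) to 3-{5-(benzyloxy)-2-[4-(benzyloxy)benzyl]phenyl}propanal F9. Addition of dianion 14 to F9 at −78 °C, which forms no acidic by-product, should give methyl 4-[4-(benzyloxy)benzyl]-7-{5-(benzyloxy)-2-[4-(benzyloxy)benzyl]phenyl}-5-hydroxy-3-oxoheptanoate F10 as a diastereomer mixture. Dess–Martin oxidation of its secondary alcohol leads back to 15.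

Step 11. The dialkoxycarbenium ion may be demethylated to the methyl ester instead of being deprotonated, and the ketene acetal may be hydrolysed during isolation. The fallback uses a silyl ketene acetal made by enolate trapping; it sets out from nitrile 20 and comes back at 26. Acidic methanolysis of 20 with aqueous work-up (HCl, MeOH; then H2O) should give methyl 3-[4-(benzyloxy)phenyl]propanoate F11. Enolization and O-silylation (LiN(i-Pr)2, t-BuMe2SiCl, THF/DMPU, −78 °C) should give tert-butyl{[3-(4-(benzyloxy)phenyl)-1-methoxyprop-1-en-1-yl]oxy}dimethylsilane F12. Under the conditions of step 12, F12 and pyrone 18 should give, after loss of CO2, either 26 directly (loss of the silanol) or the aryl silyl ether F13 (loss of methanol), named [3-(benzyloxy)-2-bromo-4,6-bis[4-(benzyloxy)benzyl]-5-(2-{5-(benzyloxy)-2-[4-(benzyloxy)benzyl]phenyl}ethyl)phenoxy](tert-butyl)dimethylsilane F13. Desilylation of F13 (Bu4NF, THF) would give 3-(benzyloxy)-2-bromo-4,6-bis[4-(benzyloxy)benzyl]-5-(2-{5-(benzyloxy)-2-[4-(benzyloxy)benzyl]phenyl}ethyl)phenol F14, and O-methylation (MeI, K2CO3, acetone) converges on 26.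

**Further compounds**

F1 | step 12 | 3-(benzyloxy)-5-methoxybenzaldehyde | COc1cc(C=O)cc(OCc2ccccc2)c1
F2 | step 12 | 3-(benzyloxy)-2,6-dibromo-5-methoxybenzaldehyde | COc1cc(OCc2ccccc2)c(Br)c(C=O)c1Br
F3 | step 12 | 3-(benzyloxy)-2,6-bis[4-(benzyloxy)benzyl]-5-methoxybenzaldehyde | COc1cc(OCc2ccccc2)c(Cc2ccc(OCc3ccccc3)cc2)c(C=O)c1Cc1ccc(OCc2ccccc2)cc1
F4 | step 12 | {5-(benzyloxy)-2-[4-(benzyloxy)benzyl]phenyl}methanol | OCc1cc(OCc2ccccc2)ccc1Cc1ccc(OCc2ccccc2)cc1
F5 | step 12 | 4-(benzyloxy)-1-[4-(benzyloxy)benzyl]-2-(bromomethyl)benzene | BrCc1cc(OCc2ccccc2)ccc1Cc1ccc(OCc2ccccc2)cc1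
F6 | step 12 | diethyl {5-(benzyloxy)-2-[4-(benzyloxy)benzyl]benzyl}phosphonate | CCOP(=O)(OCC)Cc1cc(OCc2ccccc2)ccc1Cc1ccc(OCc2ccccc2)cc1
F7 | step 12 | (E)-1-(benzyloxy)-3-methoxy-4,6-bis[4-(benzyloxy)benzyl]-5-(2-{5-(benzyloxy)-2-[4-(benzyloxy)benzyl]phenyl}ethenyl)benzene | COc1cc(OCc2ccccc2)c(Cc2ccc(OCc3ccccc3)cc2)c(/C=C/c2cc(OCc3ccccc3)ccc2Cc2ccc(OCc3ccccc3)cc2)c1Cc1ccc(OCc2ccccc2)cc1
F8 | step 5 | 3-{5-(benzyloxy)-2-[4-(benzyloxy)benzyl]phenyl}propan-1-ol | OCCCc1cc(OCc2ccccc2)ccc1Cc1ccc(OCc2ccccc2)cc1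
F9 | step 5 | 3-{5-(benzyloxy)-2-[4-(benzyloxy)benzyl]phenyl}propanal | O=CCCc1cc(OCc2ccccc2)ccc1Cc1ccc(OCc2ccccc2)cc1
F10 | step 5 | methyl 4-[4-(benzyloxy)benzyl]-7-{5-(benzyloxy)-2-[4-(benzyloxy)benzyl]phenyl}-5-hydroxy-3-oxoheptanoate (mixture of diastereomers, racemic) | COC(=O)CC(=O)C(Cc1ccc(OCc2ccccc2)cc1)C(O)CCc1cc(OCc2ccccc2)ccc1Cc1ccc(OCc2ccccc2)cc1
F11 | step 11 | methyl 3-[4-(benzyloxy)phenyl]propanoate | COC(=O)CCc1ccc(OCc2ccccc2)cc1
F12 | step 11 | tert-butyl{[3-(4-(benzyloxy)phenyl)-1-methoxyprop-1-en-1-yl]oxy}dimethylsilane (E/Z mixture) | COC(O[Si](C)(C)C(C)(C)C)=CCc1ccc(OCc2ccccc2)cc1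
F13 | step 11 | [3-(benzyloxy)-2-bromo-4,6-bis[4-(benzyloxy)benzyl]-5-(2-{5-(benzyloxy)-2-[4-(benzyloxy)benzyl]phenyl}ethyl)phenoxy](tert-butyl)dimethylsilane | CC(C)(C)[Si](C)(C)Oc1c(Br)c(OCc2ccccc2)c(Cc2ccc(OCc3ccccc3)cc2)c(CCc2cc(OCc3ccccc3)ccc2Cc2ccc(OCc3ccccc3)cc2)c1Cc1ccc(OCc2ccccc2)cc1
F14 | step 11 | 3-(benzyloxy)-2-bromo-4,6-bis[4-(benzyloxy)benzyl]-5-(2-{5-(benzyloxy)-2-[4-(benzyloxy)benzyl]phenyl}ethyl)phenol | Oc1c(Br)c(OCc2ccccc2)c(Cc2ccc(OCc3ccccc3)cc2)c(CCc2cc(OCc3ccccc3)ccc2Cc2ccc(OCc3ccccc3)cc2)c1Cc1ccc(OCc2ccccc2)cc1
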